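**Retrosynthetic overview**

- Last operation: hydrogenolysis of two benzyl ethers (on O5 and O7) from the dibenzyl ether of the target.
- Key disconnection: the aryl–acyl bond C8–C(=O). Enabling feature: the ketone carbon sits on C8 of the benzo ring, directly ortho to the lactone oxygen O1 (on C8a), and C8 is the only unsubstituted carbon ortho to O1 (the other, C4a, carries C4). This ortho-acyl aryl ester pattern is the retron of a 1,3 O→C acyl shift.
- The pyranone ring is therefore opened at O1–C2 (methyl ester) and O1 carries the 3-(4-methoxyphenyl)propanoyl group as a temporary ester tether that is not in the target. One operation moves the acyl group to C8 and lets the freed O1 close the lactone again.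
- The tethered ester comes from (4S)-5,7-bis(benzyloxy)-4-phenylchroman-2-one and 3-(4-methoxyphenyl)propanoyl chloride. The lactone comes from 3,5-bis(benzyloxy)phenol and cinnamaldehyde by iminium-catalysed Friedel–Crafts alkylation/hemiacetalisation (sets C4) and lactol oxidation.
- Ring order: the benzene rings are bought; the pyran ring is closed in step 1 (lactol), oxidised in step 2, opened in step 4 and closed for good in the key step.

Key step: step 5

Remark on the chemistry: 3,5-bis(benzyloxy)phenol, (E)-cinnamaldehyde and 3-(4-methoxyphenyl)propanoic acid are taken as commercial; locants (O1, C2, C4, C4a, C5–C8, C8a) are those of the chroman-2-one core.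

**Route**

Step 1
Reactants: 1 3,5-bis(benzyloxy)phenol; 2 (E)-cinnamaldehyde
Product: 4 (4S)-5,7-bis(benzyloxy)-4-phenylchroman-2-ol (both C2 epimers), via open-chain hydroxy aldehyde 3 (not isolated)
Conditions: (S)-α,α-diphenylprolinol TMS ether (20 mol%), PhCO2H (20 mol%), toluene, 0 °C to rt
Reagents that add atoms: none
Why: Iminium-ion catalysed Friedel–Crafts alkylation of an electron-rich phenol by an enal followed by hemiacetalisation: the CPh2(OTMS) group of the (S)-catalyst shields the Re face of the β-carbon of the (E)-iminium ion, the ring carbon ortho to the phenol OH adds to the Si face and sets C4 as S, and only ortho attack lets the hydroxyl trap the aldehyde as the lactol.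

Step 2
Reactants: 4 (4S)-5,7-bis(benzyloxy)-4-phenylchroman-2-ol
Product: 5 (4S)-5,7-bis(benzyloxy)-4-phenylchroman-2-one
Conditions: TPAP (5 mol%), NMO (1.5 equiv), 4 Å MS, CH2Cl2, rt
Reagents that add atoms: none
Why: Ley–Griffith oxidation of a lactol to the lactone, which acts only at the hemiacetal carbon and should leave C4 and the benzyl ethers untouched.

Step 3
Reactants: 6 3-(4-methoxyphenyl)propanoic acid
Product: 7 3-(4-methoxyphenyl)propanoyl chloride
Conditions: (COCl)2, DMF (cat.), CH2Cl2, 0 °C to rt
Reagents that add atoms: oxalyl chloride, ClC(=O)C(=O)Cl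
Why: Standard conversion of a carboxylic acid into its chloride with oxalyl chloride under Vilsmeier-type DMF catalysis.

Step 4
Reactants: 5 (4S)-5,7-bis(benzyloxy)-4-phenylchroman-2-one; 7 3-(4-methoxyphenyl)propanoyl chloride
Product: 9 methyl (3S)-3-[2,4-bis(benzyloxy)-6-{[3-(4-methoxyphenyl)propanoyl]oxy}phenyl]-3-phenylpropanoate, via sodium phenoxide methyl ester 8 (not isolated)
Conditions: NaOMe (1.05 equiv), MeOH–THF, 0 °C; evaporate; then 7, THF, 0 °C to rt
Reagents that add atoms: sodium methoxide, [Na+].[O-]C
Why: Transesterification of the reactive aryl lactone by methoxide should give the open-chain sodium phenoxide, whose O-acylation by the acid chloride installs the O1–acyl tether and blocks re-lactonisation, while the C4–H is not acidic enough to epimerise.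

Step 5
Reactants: 9 methyl (3S)-3-[2,4-bis(benzyloxy)-6-{[3-(4-methoxyphenyl)propanoyl]oxy}phenyl]-3-phenylpropanoate
Product: 11 (4S)-5,7-bis(benzyloxy)-8-[3-(4-methoxyphenyl)propanoyl]-4-phenylchroman-2-one, via ortho-hydroxyaryl ketone methyl ester 10 (not isolated)
Conditions: Sc(OTf)3 (10 mol%), toluene–MeNO2 (5:1), 60 °C then 85 °C (N2 sweep to remove MeOH)
Reagents that add atoms: none
Why: Sc(III) activates the aryl ester carbonyl of 9 and the acyl group passes from O1 to the adjacent ring carbon within the aryloxide/acylium contact pair (Fries rearrangement, a 1,3 O→C acyl shift) to give the ortho-hydroxyaryl ketone 10, held as a chelate between O1 and the new carbonyl. The closest known reaction type is the metal-triflate-catalysed Fries rearrangement of meta-alkoxyphenyl esters to ortho-hydroxyaryl ketones. The freed O1–H then attacks the pendant methyl ester under the same Lewis acid and closes the pyranone ring by 6-exo-trig acyl substitution with loss of methanol, so the O1–acyl ester bond (absent from the target) is traded for the C8–C(=O) bond and the lactone. No stereocentre is formed, and C4 has no ionisable bond or acidic hydrogen under these conditions and should keep its S configuration. The step needs acyl transfer to C8 and not to C6, and lactonisation on O1 only: the tether delivers from O1, whose single free ortho carbon is C8 (C4a is substituted), the C8 ketone alone can chelate to O1–H while C6 is flanked by two benzyloxy groups, and with O5 and O7 benzylated O1 is the only oxygen that can close the ring.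

Step 6
Reactants: 11 (4S)-5,7-bis(benzyloxy)-8-[3-(4-methoxyphenyl)propanoyl]-4-phenylchroman-2-one
Product: 12 (4S)-5,7-dihydroxy-8-[3-(4-methoxyphenyl)propanoyl]-4-phenyl-3,4-dihydro-2H-chromen-2-one
Conditions: H2 (1 atm), 10% Pd/C, EtOAc, rt
Reagents that add atoms: none
Why: Palladium-catalysed hydrogenolysis of aryl benzyl ethers under neutral conditions should free O5–H and O7–H while the hydrogen-bonded aryl ketone, the lactone, the anisole ether and the C4 stereocentre are not affected.

**Compound list**

1 | 3,5-bis(benzyloxy)phenol | Oc1cc(OCc2ccccc2)cc(OCc2ccccc2)c1 | starting material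
2 | (E)-cinnamaldehyde | O=C/C=C/c1ccccc1 | starting material
3 | (3S)-3-[2,4-bis(benzyloxy)-6-hydroxyphenyl]-3-phenylpropanal | O=CC[C@@H](c1ccccc1)c1c(O)cc(OCc2ccccc2)cc1OCc1ccccc1 | intermediate
4 | (4S)-5,7-bis(benzyloxy)-4-phenylchroman-2-ol (both C2 epimers) | OC1C[C@@H](c2ccccc2)c2c(OCc3ccccc3)cc(OCc3ccccc3)cc2O1 | intermediate
5 | (4S)-5,7-bis(benzyloxy)-4-phenylchroman-2-one | O=C1C[C@@H](c2ccccc2)c2c(OCc3ccccc3)cc(OCc3ccccc3)cc2O1 | intermediate
6 | 3-(4-methoxyphenyl)propanoic acid | COc1ccc(CCC(=O)O)cc1 | starting material
7 | 3-(4-methoxyphenyl)propanoyl chloride | COc1ccc(CCC(=O)Cl)cc1 | intermediate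
8 | sodium 3,5-bis(benzyloxy)-2-[(1S)-3-methoxy-3-oxo-1-phenylpropyl]phenolate | COC(=O)C[C@@H](c1ccccc1)c1c([O-])cc(OCc2ccccc2)cc1OCc1ccccc1.[Na+] | intermediate
9 | methyl (3S)-3-[2,4-bis(benzyloxy)-6-{[3-(4-methoxyphenyl)propanoyl]oxy}phenyl]-3-phenylpropanoate | COC(=O)C[C@@H](c1ccccc1)c1c(OC(=O)CCc2ccc(OC)cc2)cc(OCc2ccccc2)cc1OCc1ccccc1 | intermediate
10 | methyl (3S)-3-[4,6-bis(benzyloxy)-2-hydroxy-3-[3-(4-methoxyphenyl)propanoyl]phenyl]-3-phenylpropanoate | COC(=O)C[C@@H](c1ccccc1)c1c(O)c(C(=O)CCc2ccc(OC)cc2)c(OCc2ccccc2)cc1OCc1ccccc1 | intermediate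
11 | (4S)-5,7-bis(benzyloxy)-8-[3-(4-methoxyphenyl)propanoyl]-4-phenylchroman-2-one | COc1ccc(CCC(=O)c2c(OCc3ccccc3)cc(OCc3ccccc3)c3c2OC(=O)C[C@H]3c2ccccc2)cc1 | intermediate
12 | (4S)-5,7-dihydroxy-8-[3-(4-methoxyphenyl)propanoyl]-4-phenyl-3,4-dihydro-2H-chromen-2-one | COc1ccc(CCC(=O)c2c(O)cc(O)c3c2OC(=O)C[C@H]3c2ccccc2)cc1 | target

**Step count and risks**

Total steps: 6. Longest linear sequence: 5 steps (1, 2, 4, 5, 6); step 3 is a one-step branch.

Steps most likely to fail:

1. Step 5 (key step). The acyl group may escape the contact pair and be delivered to the para carbon C6 or to another molecule, which would lose the ortho control. The Lewis acid may also cleave or transfer benzyl groups at the temperature needed for ring closure. The fallback is an anionic, strictly ortho acyl shift that sets out from 5 and comes back at 11. Lactone 5 would be opened with catalytic NaOMe in MeOH at 0 °C and quenched cold with AcOH to give methyl (3S)-3-[2,4-bis(benzyloxy)-6-hydroxyphenyl]-3-phenylpropanoate F1. Amine-mediated ortho-bromination of this phenol (NBS, cat. i-Pr2NH, CH2Cl2, 0 °C) should give methyl (3S)-3-[4,6-bis(benzyloxy)-3-bromo-2-hydroxyphenyl]-3-phenylpropanoate F2. Acylation with 7 (Et3N, DMAP, CH2Cl2) should give methyl (3S)-3-[4,6-bis(benzyloxy)-3-bromo-2-{[3-(4-methoxyphenyl)propanoyl]oxy}phenyl]-3-phenylpropanoate F3. Bromine–lithium exchange (n-BuLi, THF, −100 °C) should outrun addition to the esters, and the aryllithium should be trapped at once by the neighbouring ester carbonyl (anionic Fries rearrangement) to give 10 after protonation. Catalytic TsOH in toluene at 60 °C should then close the lactone to 11.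

2. Step 1. Alkylation may occur through the carbon between the two benzyloxy groups (para to OH), the product may be alkylated a second time, or facial control in the addition to the iminium ion may be weak. The fallback sets out from 1 and comes back at 5. Palladium-catalysed hydroarylation/lactonisation of 1 with ethyl propiolate (Pd(OAc)2 cat., NaOAc, HCO2H, rt) should give 5,7-bis(benzyloxy)-2H-chromen-2-one F4. Rhodium-catalysed asymmetric 1,4-addition of phenylboronic acid (Rh(acac)(C2H4)2, (S)-SEGPHOS, dioxane–H2O, 60 °C) should then give 5 directly. The ligand antipode is chosen from the facial preference of this ligand family in 4-arylations of coumarins, so the catalyst face and not a remote substituent sets C4.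

3. Step 6. Hydrogenolysis may run on into reduction of the aryl ketone, or the lactone acyl may migrate from O1 to the newly freed O5–H on prolonged contact with the catalyst. The fallback sets out from 11 and comes back at 12: Lewis-acid debenzylation with BCl3 and pentamethylbenzene as cation scavenger (CH2Cl2, −78 °C, cold mildly acidic work-up). This should remove both benzyl groups without hydrogen and leave the anisole methyl ether, which is not activated by a neighbouring carbonyl, in place. It makes no new compound (F0).

**Further compounds**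

F1 | step 5 | methyl (3S)-3-[2,4-bis(benzyloxy)-6-hydroxyphenyl]-3-phenylpropanoate | COC(=O)C[C@@H](c1ccccc1)c1c(O)cc(OCc2ccccc2)cc1OCc1ccccc1
F2 | step 5 | methyl (3S)-3-[4,6-bis(benzyloxy)-3-bromo-2-hydroxyphenyl]-3-phenylpropanoate | COC(=O)C[C@@H](c1ccccc1)c1c(O)c(Br)c(OCc2ccccc2)cc1OCc1ccccc1
F3 | step 5 | methyl (3S)-3-[4,6-bis(benzyloxy)-3-bromo-2-{[3-(4-methoxyphenyl)propanoyl]oxy}phenyl]-3-phenylpropanoate | COC(=O)C[C@@H](c1ccccc1)c1c(OC(=O)CCc2ccc(OC)cc2)c(Br)c(OCc2ccccc2)cc1OCc1ccccc1
F4 | step 1 | 5,7-bis(benzyloxy)-2H-chromen-2-one | O=C1C=Cc2c(OCc3ccccc3)cc(OCc3ccccc3)cc2O1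
F0 | step 6 | none | none
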